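The constants were chosen freely; the flask was simulated.

The flask holds 0.098 M of J against 0.245 M of Q, so the reagent is charged in excess, by amount, but that surplus does not say what J will actually meet.

J 0.098 M; Q 0.245 M; time 5.0 min; volume of the second phase over the first 0.50

1. how much J.G there is at 5.0 min, in percent of the J charged
2. part of the J charged that has reacted at 5.0 min

    G ⇌ Q, rate k1*([G] - [Q]/K1) per volume of the first phase (K1 = 0.67, k1 = 0.21 s⁻¹)
    J + G → J.G (k2 = 0.12 M⁻¹ s⁻¹)
    G + J.G → G.J.G (k3 = 0.063 M⁻¹ s⁻¹)
    J + J.G → J.J.G (k4 = 0.45 M⁻¹ s⁻¹)
    J.G ⇌ Z (K5 = 1.8, k5 = 0.055 s⁻¹)
    2 G → G2 (k6 = 0.28 M⁻¹ s⁻¹)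

Start with the state the feed reaches. Q and G share themselves out within about 1.19 s, which puts 0.184 M of G in the first phase. Then G pairs off to G2, and the reservoir sinks with it. At first pairing takes each G faster than J does, at 0.103 s⁻¹ against 0.0118 s⁻¹. So G falls as one over time, on a scale of 13.0 s, far shorter than the 5.0 min of the run.

What J feels from G, then, is the integral of G over time. I call the turn count the rate constant of J + G times that integral. It equals 0.286 times the logarithm of one plus time over the scale, which gives 0.910 at the asked time.

Two people read this count differently. One says each turn takes one J, so J left is 40.3% and the part reacted is 59.7%, with J.G plentiful. The other notes that J.G has a half-life of 0.26 min against J by that step by itself, at the charged amounts, short against the run. Each J.G should then take a second J, leaving 16.2% of J and 83.8% reacted.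

I side with the second, and my count gives no figure for J.G. The forecast, also on that side, says 3.5% and 78%, the second below my 83.8%: “J continues to be consumed mainly through J + J.G, with Z acting as a buffer”.

The flask gives 3.68% and 77.6%, with the forecast.

With 22% of J left, this flask ran at 1.64 J per turn, nearer two than one, and 64.1% of the J charged sits in J.J.G. One J per turn has its region early: at 0.500 min the count is 0.342, which gives 71.0% of J against 50.5% for two, and this flask read 65.5%. The neighbouring flask, the same charge read at 2.0 min, has a count of 0.665, which brackets J between 51.4% and 26.4%; it stands at 38.1%, or 1.45 J per turn.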